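## The problem

Compound 13, 3,6-dibromo-2-(2,4-dibromophenoxy)phenol, consists of two benzene rings joined through a single ether oxygen and has no stereocenter, so every difficulty is one of regiochemistry and chemoselectivity. Ring A carries the hydroxyl at C1 and the aryloxy oxygen at C2 as neighbours, each flanked on its outer side by a bromine, at C6 and at C3. Electrophilic bromination of a catechol derivative goes para to oxygen, to C4 and C5, so these two bromines have to arrive with the building block. Ring B has bromine ortho and para to its oxygen, the ordinary outcome of phenol bromination, and can be bought as 2,4-dibromophenol 7. The diaryl ether bond is crowded on both sides, and the two oxygens of ring A must be told apart. Four aryl C–Br bonds rule out alkyllithium reagents, reducing metals under forcing conditions and most metal-catalysed C–O couplings. The enabling feature is that C1 and C2 are adjacent, both oxygen-bearing and bracketed by C6–Br and C3–Br: removing both C–O bonds leaves the C1≡C2 triple bond of 3,6-dibromobenzyne 10, whose two carbons are equivalent by symmetry, so a nucleophilic and an electrophilic oxygen can be added across it with no regiochemical question.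

## Retrosynthesis

**Target 13 to tert-butyl ether 12.** The first cut is the O–C(CH3)3 bond on the C1 oxygen. tert-Butyl is chosen over methyl or benzyl because an electrophilic tert-butoxy donor delivers it directly in the key step. It also leaves under mild acid, to which the diaryl ether and the four C–Br bonds are indifferent. Compound 12 is no simpler in skeleton, but its capped oxygen cannot act as a nucleophile in the step before. The forward reaction only has to ionise a tertiary alkyl–oxygen bond beside a deactivated ring.

**Ether 12 to triflate 6, phenol 7 and perester 8.** Both C–O bonds on ring A are cut together. C2–O(aryl) is cut with oxygen as the nucleophile, phenoxide 9 from 7, and C1–O(tert-butyl) with oxygen as the electrophile, the peroxide oxygen of 8. What is left of ring A is aryne 10, released from 6. The neighbouring cut, of the diaryl ether bond alone, leads to a mono-protected catechol carrying both ring A bromines; that would require differentiating two equivalent oxygens and then a hindered C–O coupling in the presence of four aryl bromides. The double cut avoids both, because the first oxygen adds as an anion and the second is delivered to aryl anion 11. The simplification is large: 12 falls to a commercial phenol, a commercial perester and a nine-carbon aryne precursor. The forward step must release 10 slowly, let 9 add through oxygen, and let 11 reach the tert-butoxy oxygen of 8 before it finds a proton or expels its ortho bromide.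

**Triflate 6 to silylphenol 5.** The S–O bond is cut. An ortho-silylaryl triflate is preferred over an ortho-dihalide/metal precursor because fluoride activation leaves the ring bromines untouched, whereas metal–halogen exchange could not distinguish them from a leaving halogen. The forward step is an O-sulfonylation of a hindered, fairly acidic phenol.

**Silylphenol 5 to silyl ether 2 and phenol 1.** The C–Si bond is cut and silicon returned to oxygen: a 1,3 O→C silyl shift in aryllithium 3 gives phenoxide 4. Aryllithium 3 comes from 2 by deprotonation at the one ring position flanked by both oxygen and bromine, and 2 comes from 1 by O-silylation. This uses the C–H acidity that the substituents create and leaves both bromines alone, unlike a halogen–lithium exchange on a tribromophenol. Phenol 1 is commercial and already holds its bromines at the positions that become C3 and C6 of ring A. The forward reaction needs an amide base, not an alkyllithium, and a temperature low enough that 3 rearranges before it can eliminate its ortho bromide.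

## Roads not taken

Alternative 1: Ring A is cut at C4–C5 and at both C–Br bonds, which leads back to the enediyne 4,5-diethynyl-2,2-dimethyl-1,3-dioxole A1. On heating, Bergman cycloaromatisation of A1 would join the alkyne termini, and the para-diradical would take two bromine atoms from a bromine-atom donor to give 4,7-dibromo-2,2-dimethyl-1,3-benzodioxole A2.
- Merits: the bromines land exactly on the radical carbons, ortho to the oxygens, by mechanism. Cycloaromatisation with halogen-atom trapping is a known reaction type, so in precedent this key step is ahead of the chosen one.
- Weak points: A1 is an electron-rich enediyne whose alkynes are splayed apart by the five-membered ring, so cyclisation would need high temperature, where polymerisation and hydrogen abstraction compete with bromine transfer. A1 itself needs a multistep synthesis.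
- Comparison: A2 is only a protected catechol. The diaryl ether is not made, the two oxygens still have to be differentiated after acetonide removal, and the hindered arylation remains. The chosen plan forms both C–O bonds and the diaryl ether in one operation from a precursor three steps from 1, and desymmetrises in the same step.

Alternative 2: Ring A is cut at C1–C6 and C2–C3. The four-carbon piece is 2,5-dibromothiophene 1,1-dioxide A3. The two-carbon piece is 2,4-dibromo-1-{[2,2-bis(trimethylsilyloxy)ethenyl]oxy}benzene A4, a ketene bis(silyl) acetal reached from 7 by O-alkylation with a haloacetate and double silylation. Inverse-demand [4+2] cycloaddition of A4 to A3, cheletropic loss of the sulfone bridge and 1,2-elimination of silanol would give [3,6-dibromo-2-(2,4-dibromophenoxy)phenoxy]trimethylsilane A5, the trimethylsilyl ether of 13.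
- Merits: the diene A3 is symmetric, so no regiochemistry arises. The diaryl ether oxygen is attached by a simple alkylation, never at a crowded aromatic carbon. The silyl group of A5 falls off on work-up, and no aryl anion sits next to bromine. In these respects, and in the precedent for each elementary event, this road is at least as good as the chosen one and equally short.
- Weak points: halogenated thiophene dioxides such as A3 need strong oxidants to make and tend to dimerise. Both new bonds must form at bromine-bearing termini, while conjugate addition at the unsubstituted sulfone β-carbons competes. Making A4 needs a strong amide base on a ring whose C3'–H lies between two bromines.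
- Comparison: the chosen plan sets against the route through A5 three shelf-stable components (two commercial), no oxidant, no labile diene, and a modular step that accepts other phenoxides.

Alternative 3: Ring B is cut at C1'–C2' and C5'–C6'. The pieces are 3,5-dibromo-2H-pyran-2-one A6 and 1,4-dibromo-2-(ethynyloxy)-3-methoxybenzene A8, the ynol ether derived from 3,6-dibromo-2-methoxyphenol A7. Cycloaddition of A8 across C3 and C6 of A6 and decarboxylation of the bridged lactone would give 1,4-dibromo-2-(2,4-dibromophenoxy)-3-methoxybenzene A9, to be demethylated.
- Merits: A6 is a stable, well-behaved diene. Polarisation of the ynol ether A8 (nucleophilic terminal carbon to the electrophilic C6 of A6) predicts the required regiochemistry. The hindered ether oxygen is again in place before the ring is made.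
- Weak points: the road builds the ring that can be bought, and leaves the hard one unsolved, since A7 has the same awkward ring A pattern and must be made separately. Aryl ethynyl ethers such as A8 are labile, and their usual preparation by alkyllithium-induced elimination is at odds with aryl bromides. A Lewis-acid demethylation of A9 is added at the end.
- Comparison: the cycloaddition leading to A9 is better precedented than the key step chosen here. The chosen plan sets against it that ring A's substitution pattern is generated by the key step itself, in fewer operations overall.

Key step: step 4

## Route

Step 1
Reactants: 1 2,5-dibromophenol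
Product: 2 (2,5-dibromophenoxy)trimethylsilane
Conditions: (Me3Si)2NH, THF, 65 °C; concentrate, use crude
Reagents that add atoms: hexamethyldisilazane, C[Si](C)(C)N[Si](C)(C)C
Why: O-silylation of an acidic phenol with a silazane, with ammonia as the only co-product; no base or salt is carried into the metalation.

Step 2
Reactants: 2 (2,5-dibromophenoxy)trimethylsilane
Product: 5 3,6-dibromo-2-(trimethylsilyl)phenol, via [3,6-dibromo-2-(trimethylsilyloxy)phenyl]lithium 3 (not isolated), via lithium 3,6-dibromo-2-(trimethylsilyl)phenoxide 4 (not isolated)
Conditions: LiN(iPr)2, THF, −78 °C → rt; aq NH4Cl
Reagents that add atoms: none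
Why: Directed ortho-metalation followed by retro-Brook rearrangement: the hydrogen between the silyloxy group and bromine is the most acidic, an amide base does not exchange aryl bromides, and the 1,3 O→C silyl shift is driven by formation of the lithium phenoxide.

Step 3
Reactants: 5 3,6-dibromo-2-(trimethylsilyl)phenol
Product: 6 3,6-dibromo-2-(trimethylsilyl)phenyl trifluoromethanesulfonate
Conditions: Tf2O, pyridine, CH2Cl2, 0 °C
Reagents that add atoms: trifluoromethanesulfonic anhydride, O=S(=O)(OS(=O)(=O)C(F)(F)F)C(F)(F)F
Why: Standard O-triflation of a phenol with an amine base; the aryl–silicon bond and the bromides are inert to the anhydride at 0 °C.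

Step 4
Reactants: 6 3,6-dibromo-2-(trimethylsilyl)phenyl trifluoromethanesulfonate, 7 2,4-dibromophenol, 8 tert-butyl perbenzoate
Product: 12 1,4-dibromo-2-tert-butoxy-3-(2,4-dibromophenoxy)benzene, via potassium 2,4-dibromophenoxide 9 (not isolated), via 3,6-dibromobenzyne 10 (not isolated), via [3,6-dibromo-2-(2,4-dibromophenoxy)phenyl]potassium 11 (not isolated)
Conditions: 7, KH, THF, 0 °C; then 8 (5 equiv), KF, 18-crown-6, 6 added over 4 h, THF, −20 → 0 °C
Reagents that add atoms: none
Why: Proposed new method: fluoride attacks silicon of 6 and triflate leaves to give the symmetric aryne 10, the crown-separated phenoxide 9 adds through oxygen, and the resulting in-plane aryl anion 11, stabilised inductively by the flanking bromine and aryloxy group, attacks the tert-butoxy oxygen of 8 in an SN2-type displacement of benzoate. The closest known reaction types are fluoride-triggered three-component couplings of arynes with a nucleophile and an electrophile (amine plus CO2), O-arylation of phenols by arynes, and etherification of aryl Grignard reagents with tert-butyl perbenzoate. No ring is closed and no stereocenter is formed. Regiochemistry cannot arise because the two aryne carbons of 10 are equivalent. The step needs oxygen attack of 9 on 10 to beat acyl attack on 8; acyl transfer from a perester to the much less basic dibromophenoxide should be uphill and reversible. It also needs capture of 11 by 8 to beat protonation and loss of the ortho bromide; a proton-free medium with the phenoxide preformed by KH and no acetonitrile, a fivefold excess of 8 and slow addition of 6 at low temperature are meant to secure this. The tert-butyl cap keeps the new oxygen from re-entering as a nucleophile toward 10.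

Step 5
Reactants: 12 1,4-dibromo-2-tert-butoxy-3-(2,4-dibromophenoxy)benzene
Product: 13 3,6-dibromo-2-(2,4-dibromophenoxy)phenol
Conditions: CF3CO2H, CH2Cl2, 0 °C → rt
Reagents that add atoms: none
Why: Acid-mediated E1 cleavage of an aryl tert-butyl ether with loss of isobutene; the diaryl ether and aryl bromides are stable to the acid, and the doubly brominated ring A is too deactivated for Friedel–Crafts re-alkylation.

## Compound list

1 | 2,5-dibromophenol | Oc1cc(Br)ccc1Br | starting material
2 | (2,5-dibromophenoxy)trimethylsilane | C[Si](C)(C)Oc1cc(Br)ccc1Br | intermediate
3 | [3,6-dibromo-2-(trimethylsilyloxy)phenyl]lithium | [Li]c1c(Br)ccc(Br)c1O[Si](C)(C)C | intermediate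
4 | lithium 3,6-dibromo-2-(trimethylsilyl)phenoxide | [Li+].[O-]c1c(Br)ccc(Br)c1[Si](C)(C)C | intermediate
5 | 3,6-dibromo-2-(trimethylsilyl)phenol | C[Si](C)(C)c1c(Br)ccc(Br)c1O | intermediate
6 | 3,6-dibromo-2-(trimethylsilyl)phenyl trifluoromethanesulfonate | C[Si](C)(C)c1c(Br)ccc(Br)c1OS(=O)(=O)C(F)(F)F | intermediate
7 | 2,4-dibromophenol | Oc1ccc(Br)cc1Br | starting material
8 | tert-butyl perbenzoate | CC(C)(C)OOC(=O)c1ccccc1 | starting material
9 | potassium 2,4-dibromophenoxide | [K+].[O-]c1ccc(Br)cc1Br | intermediate
10 | 3,6-dibromobenzyne (1,4-dibromo-2,3-didehydrobenzene) | BrC1=CC=C(Br)C#C1 | intermediate
11 | [3,6-dibromo-2-(2,4-dibromophenoxy)phenyl]potassium | [K]c1c(Br)ccc(Br)c1Oc1ccc(Br)cc1Br | intermediate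
12 | 1,4-dibromo-2-tert-butoxy-3-(2,4-dibromophenoxy)benzene | CC(C)(C)Oc1c(Br)ccc(Br)c1Oc1ccc(Br)cc1Br | intermediate
13 | 3,6-dibromo-2-(2,4-dibromophenoxy)phenol | Oc1c(Br)ccc(Br)c1Oc1ccc(Br)cc1Br | target

## Step count and risks

Total step count: 5. Longest linear sequence: 5 steps (1 → 2 → 5 → 6 → 12 → 13).

**Step 4 (key step, the one step that carries the label "Proposed new method:").** The most likely failure is that oxygen transfer from 8 to aryl anion 11 is outrun. The anion can lose its ortho bromide, generating a second aryne and oligomeric ethers, or it can take a proton from the medium and give the simple diaryl ether. Attack of the anion at the perester carbonyl is a further leak. All three follow from the short lifetime of an unstabilised aryl anion that has to find an intermolecular partner.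

The fallback uses known chemistry, sets out from 6 and comes back to the route at 13. Aryne 10 would be generated from 6 with CsF in acetonitrile in the presence of the nitroxide TEMPO, whose radical double addition across arynes is established; this should give 1,1'-[(3,6-dibromo-1,2-phenylene)bis(oxy)]bis(2,2,6,6-tetramethylpiperidine) F1. Reductive N–O cleavage with Zn in acetic acid should then give 3,6-dibromobenzene-1,2-diol F2. The arylating agent would be (2,4-dibromophenyl)(2,4,6-trimethoxyphenyl)iodonium 4-methylbenzenesulfonate F3, prepared in one pot from 2,4-dibromo-1-iodobenzene with mCPBA and 4-methylbenzenesulfonic acid, followed by 1,3,5-trimethoxybenzene. F2, used in twofold excess with KOtBu in THF, would be mono-arylated by this salt under metal-free conditions; the electron-rich trimethoxyphenyl ligand stays on iodine and the electron-poor, ortho-substituted dibromophenyl group is transferred to oxygen. The two catechol oxygens are equivalent, and the second is shielded after the first arylation, so 13 should form directly, bypassing 12.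

**Step 2.** The ortho-bromoaryllithium 3 may eliminate its bromide or pass bromine to another ring before the silyl shift occurs, and deprotonation may be incomplete on the labile silyl ether. The fallback replaces the intramolecular silyl shift by external in-situ trapping on a stronger directing group; it sets out from 1 and comes back at 5. Phenol 1 would be converted with MOMCl and iPr2NEt into 1,4-dibromo-2-(methoxymethoxy)benzene F4. F4 would be treated with LiN(iPr)2 in THF at −78 °C with Me3SiCl already present, so that the anion is silylated as it forms, giving [3,6-dibromo-2-(methoxymethoxy)phenyl]trimethylsilane F5. Brief treatment of F5 with dilute HCl in methanol, stopped before the aryl–silicon bond is attacked, would remove the acetal and return 5.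

**Step 3.** Sulfonylation of the di-ortho-substituted, weakly nucleophilic phenol may be slow, giving time for protodesilylation by the pyridinium salt or silyl transfer back to oxygen. The fallback avoids the free phenol altogether; it sets out from 2 and comes back at 6. The metalation of step 2 would be run as before, and the lithium phenoxide 4 would be sulfonylated in the same flask with PhNTf2, an amine-tolerant triflyl donor, in place of the aqueous quench. No new compound arises.

## Further compounds

F1 | step 4 | 1,1'-[(3,6-dibromo-1,2-phenylene)bis(oxy)]bis(2,2,6,6-tetramethylpiperidine) | CC1(C)CCCC(C)(C)N1Oc1c(Br)ccc(Br)c1ON1C(C)(C)CCCC1(C)C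
F2 | step 4 | 3,6-dibromobenzene-1,2-diol | Oc1c(Br)ccc(Br)c1O
F3 | step 4 | (2,4-dibromophenyl)(2,4,6-trimethoxyphenyl)iodonium 4-methylbenzenesulfonate | COc1cc(OC)c([I+]c2ccc(Br)cc2Br)c(OC)c1.Cc1ccc(cc1)S([O-])(=O)=O
F4 | step 2 | 1,4-dibromo-2-(methoxymethoxy)benzene | COCOc1cc(Br)ccc1Br
F5 | step 2 | [3,6-dibromo-2-(methoxymethoxy)phenyl]trimethylsilane | COCOc1c(Br)ccc(Br)c1[Si](C)(C)C
F0 | step 3 | none | none
A1 | alternative 1 | 4,5-diethynyl-2,2-dimethyl-1,3-dioxole | C#CC1=C(C#C)OC(C)(C)O1
A2 | alternative 1 | 4,7-dibromo-2,2-dimethyl-1,3-benzodioxole | CC1(C)Oc2c(Br)ccc(Br)c2O1
A3 | alternative 2 | 2,5-dibromothiophene 1,1-dioxide | O=S1(=O)C(Br)=CC=C1Br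
A4 | alternative 2 | 2,4-dibromo-1-{[2,2-bis(trimethylsilyloxy)ethenyl]oxy}benzene | C[Si](C)(C)OC(O[Si](C)(C)C)=COc1ccc(Br)cc1Br
A5 | alternative 2 | [3,6-dibromo-2-(2,4-dibromophenoxy)phenoxy]trimethylsilane | C[Si](C)(C)Oc1c(Br)ccc(Br)c1Oc1ccc(Br)cc1Br
A6 | alternative 3 | 3,5-dibromo-2H-pyran-2-one | O=C1OC=C(Br)C=C1Br
A7 | alternative 3 | 3,6-dibromo-2-methoxyphenol | COc1c(Br)ccc(Br)c1O
A8 | alternative 3 | 1,4-dibromo-2-(ethynyloxy)-3-methoxybenzene | COc1c(Br)ccc(Br)c1OC#C
A9 | alternative 3 | 1,4-dibromo-2-(2,4-dibromophenoxy)-3-methoxybenzene | COc1c(Br)ccc(Br)c1Oc1ccc(Br)cc1Br
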